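I bracketed the ratio at the end of the flask.

| flask | solid substrate | reagent | remark | time |
|---|---|---|---|---|
| teal | 0.010 M | 0.020 M | run made earlier |  |
| violet | 0.015 M | 0.020 M | run made earlier |  |
| red | 0.020 M | 0.030 M | run made earlier |  |
| flask | 0.020 M | 0.0200 M |  | 2.0 d |

- teal (time / d: target / %, isomer of the product / %): 0.500: 95.7, 4.3; 1.04: 95.6, 3.6; 1.25: 95.7, 4.4; 2.08: 95.9, 4.4; 2.50: 95.9, 4.1
- violet (time / d: target / %, isomer of the product / %): 0.208: 91.6, 5.2; 0.333: 93.9, 5.4; 0.625: 94.3, 5.5; 1.25: 94.9, 5.5; 2.50: 94.5, 5.5
- red (time / d: target / %, isomer of the product / %): 0.500: 96.8, 3.7; 1.04: 96.4, 3.6; 1.25: 96.7, 3.5; 2.08: 96.7, 3.4; 2.50: 96.9, 3.3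

(standard deviation of a reading: 0.3 percentage points)

- given per volume of solution although it is solid: solid substrate
- what was read earlier has a scatter of 0.3 percentage points, one standard deviation
- at the start none of the solid substrate is in solution

* ratio of target to isomer of the product at 15 min
* ratio of target to isomer of the product at 2.0 d
* which of target and isomer of the product there is more of at 2.0 d

The isomer share stood flat in time within each run, and the last readings, 3.3% in red, 4.1% in teal and 5.5% in violet, rose as the reagent present through the conversion fell, so I took the rate of isomer over that of target to be a constant concentration divided by the reagent present. Integrated over the reagent used, the last violet reading gave 5.95 × 10⁻⁴ M, and the last teal and red readings gave 5.92 × 10⁻⁴ M and 6.01 × 10⁻⁴ M. I carried this split, the reagent level at which both products form equally fast; reagent over split is the local selectivity factor.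

For the flask I assumed full conversion by 2.0 d. If isomer takes no reagent, the reagent left equals the isomer, and isomer = split × ln(reagent charged / isomer), solved by repeated substitution, gives 0.00153 M of isomer and the upper bound on the ratio, 12.1. If isomer takes reagent too, isomer = split × ln((reagent charged + split) / split) gives the lower bound, 8.48. The first violet reading, at 0.208 d, came later than 15 min, so I bracketed nothing there.

The forecast, reasoning that “the final ratio is set by the charges”, gave 32 at 15 min and 12 at 2.0 d, on the upper edge of my bracket, with target ahead.

The flask gave 57.1 at 15 min and 9.08 at 2.0 d, inside the bracket, with target at 89.5% against 9.86%.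

    reagent + other conformer → isomer of the product (k = 549 /M/h)
    starting material + reagent → target (k = 76.4 /M/h)
    solid substrate ⇌ starting material, rate k3*(cs3 - [starting material]) while solid is left; crystals form when [starting material] > cs3 (solubility = 16.0 mM, k = 2.77 /h)
    starting material ⇌ other conformer (K = 1.29, k = 0.0484 /h)

At 0.0133 d in the flask, starting material went to target 28 times as fast as to other conformer, forward step alone. At 2.00 d the reagent left, 0.64% of its charge or 1.28 × 10⁻⁴ M, lay below the split, and the target path used reagent at 0.27 of the rate of the isomer path. For the neighbour charged with 0.034 M of reagent, the reagent-taking form with the split gives a ratio of 37.9, and that neighbour stood at 35.8 at 2.0 d.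

The readings were generated by integration with constants of no real substance, noise included.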